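You want to know how the rate of making product at 30% conversion answers a change in the charge of free catalyst, in the flask whose first minutes are the midnight run.

all flasks: starting material 0.050 M; free catalyst 0.14 mM

| charge | partner | protic impurity | remark |
|---|---|---|---|
| midnight | 0.035 M | 0.050 M | the very flask that is asked about, followed so far |
| flask | 0.0350 M | 0.0500 M |  |

midnight run (percent of the starting material charged)

| time / s | product / % | starting material / % |
|---|---|---|
| 10.0 | 0.9 | 97.1 |
| 20.0 | 0.7 | 96.0 |
| 40.0 | 2.8 | 90.7 |
| 60.0 | 3.1 | 86.7 |
| 80.0 | 5.1 | 83.1 |
| 120 | 7.1 | 76.1 |

(standard deviation of a reading: 0.5 percentage points)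

1. factor on the rate of making product when 30% of the starting material are converted if free catalyst is charged twice over
2. factor on the rate when 30% of the starting material are converted if free catalyst is charged at 0.015 mM instead

- no earlier run changes the charge of free catalyst; that part of a forecast is a guess

No run varies the catalyst, so first order in free catalyst and in partner is my assumption. The first way is then plain proportion:

  doubled: 2; at 0.015 mM: x = 0.107

But that treats partner as equal in flasks that have spent different amounts of it, so the second way counts partner.

The midnight run loses more starting material than it shows as product. Call the product share of the loss φ: it reads 0.297 at 120 s and 0.301 at 40.0 s, with no drift beyond the scatter. Free catalyst is 0.280% of the starting material, less than the 16.8% missing at 120 s, so it cannot hold that mass. I take the rest to be an uncatalysed loss to protic impurity. Then S = φ/(1 − φ) = 0.423, the rate of making product over the rate of that side loss (a selectivity factor), and S scales with the catalyst charge by a factor x.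

With one partner used per product, the fraction of partner left at 30% conversion is L = 1 − (starting material converted)·φ/(partner charged), where φ = xS/(1 + xS):

  this flask: L = 0.873
  doubled: φ = 0.458, L = 0.804, factor 1.84
  at 0.015 mM: φ = 0.0433, L = 0.981, factor 0.120

The two ways part, and I commit to the second, since the fraction of partner left at 30% conversion is less with the doubled charge than in this flask and more at 0.015 mM.

The forecast, reading the loss as “a parallel drain rather than a build-up of intermediate”, gives 1.9 and 0.115, a little off my figures.

The simulation gives 1.88 and 0.120.

    partner + free catalyst ⇌ catalyst intermediate A (K = 56.0 M⁻¹, k = 1400 M⁻¹ min⁻¹)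
    starting material + catalyst intermediate A ⇌ catalyst intermediate B (K = 180 M⁻¹, k = 13000 M⁻¹ min⁻¹)
    catalyst intermediate B ⇌ by-product + catalyst intermediate C (K = 0.0190 M, k = 44.0 min⁻¹)
    catalyst intermediate C → free catalyst + product (k = 44.0 min⁻¹)
    starting material + protic impurity → quenched substrate (k = 2.10 M⁻¹ min⁻¹)

For the doubled charge, the partner count misses by 0.0400 and the proportion by 0.120; at 0.015 mM the count gives 0.120 beside 0.120, the proportion 0.107. In this flask, product over quenched substrate, S read from what has accumulated, is 0.394 at 1.00 min and 0.522 at 5.00 min, below and above S, while starting material falls from 86.8% to 51.6%. The conversion into quenched substrate has 72% of its turnover up to 10.0 min behind it at 5.00 min, and at 10.0 min product over quenched substrate in this flask stands at 0.649.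

The earlier runs and the new flask were generated by integration with made-up constants.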